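**Strategy.** Cyclointegrin is cut at the two bonds that tie ring B to the oxocine ring: O–C2' and C1'–C2. Because C1' and C2' are adjacent, the eight-membered oxocine ring is a six-membered δ-lactone (6,6-dimethyloxan-2-one) with the ortho-phenylene of ring B inserted into its acyl C–O bond. In one flask, a 2-fluoroaryllithium acylates the lactone (C1'–C2) and the tertiary alkoxide thus released displaces the ortho fluoride, now activated by the new ketone (O–C2'), giving a benzoxocinone. The lactone carbonyl carbon becomes C2 and its oxygen O1 when the pyranone is annulated onto this ketone with a 2,6-difluoro-4-methoxybenzoyl unit (ring A). The last fluoride is then exchanged for oxygen and both benzyl groups are removed.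

Key step: step 2

Remark: atoms are named with the flavone numbering of the target throughout (O1, C2, C3, C4 in the pyranone; C1' to C6' in ring B; the oxocine oxygen sits on C2'). Cyclointegrin has no stereocenter, so no stereocontrol is needed.

Step 1
Reactants: 1 2,2-dimethylcyclopentanone
Product: 2 6,6-dimethyloxan-2-one
Conditions: mCPBA, CH2Cl2, 0 °C to rt
Reagents that add atoms: mCPBA (3-chloroperoxybenzoic acid), O=C(OO)c1cccc(Cl)c1
Why: Baeyer–Villiger oxidation in which the quaternary α-carbon migrates in preference to the CH2 group, so oxygen is inserted between the carbonyl carbon and the C(CH3)2 carbon to give the δ-lactone.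

Step 2
Reactants: 2 6,6-dimethyloxan-2-one; 3 4-(benzyloxy)-1-bromo-2-fluorobenzene
Product: 7 9-(benzyloxy)-2,2-dimethyl-3,4,5,6-tetrahydro-2H-1-benzoxocin-6-one, via aryllithium 4 (not isolated), via lactolate 5 (not isolated), via keto alkoxide 6 (not isolated)
Conditions: 3, t-BuLi (2.0 equiv), THF, −78 °C; then 2, −78 °C; then DMPU, 0.01 M, −78 to 65 °C
Reagents that add atoms: none
Why: Bromine–lithium exchange (the second equivalent of t-BuLi destroys t-BuBr, so no alkyl halide is left to cap the alkoxide) gives 4, which adds once to 2 to give the tetrahedral lactolate 5, stable at −78 °C, so that no second addition should occur. On warming in THF/DMPU, 5 opens to keto alkoxide 6, in which the new ketone activates the ortho C–F bond and the liberated tertiary alkoxide displaces fluoride by addition–elimination through a Meisenheimer intermediate stabilised by the C2 carbonyl, with loss of LiF. The closest known reaction types are the acylation of aryllithiums by lactones to δ-hydroxy ketones and the intramolecular SNAr of alkoxides on ortho-fluoroaryl ketones; run in one flask, their net result is insertion of the C1'–C2' unit into the acyl C–O bond. The only ring closed is the eight-membered oxocine, by attack of O on C2' (the attacked C1'=C2' unit lies inside the new ring, formally 8-endo), while the six-membered lactone opens, so the change is a two-atom ring expansion. No stereocenter is formed. The step needs carbon at C1' and oxygen at C2', which the fixed positions of Br and F in 3 secure, and it needs ring closure to beat oligomerisation, which high dilution, the gem-dimethyl group and the precipitation of LiF should favour.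

Step 3
Reactants: 8 2,6-difluoro-4-methoxybenzoic acid
Product: 9 2,6-difluoro-4-methoxybenzoyl chloride
Conditions: (COCl)2, DMF (cat.), CH2Cl2, 0 °C to rt
Reagents that add atoms: oxalyl chloride, O=C(Cl)C(=O)Cl
Why: Standard conversion of a carboxylic acid into its chloride through the chloroiminium species formed from oxalyl chloride and catalytic DMF; the aryl fluorides and the methyl ether are inert.

Step 4
Reactants: 7 9-(benzyloxy)-2,2-dimethyl-3,4,5,6-tetrahydro-2H-1-benzoxocin-6-one; 9 2,6-difluoro-4-methoxybenzoyl chloride
Product: 11 4'-O-benzyl-5-deoxy-5-fluorocyclointegrin, via diketone 10 (not isolated)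
Conditions: LiN(SiMe3)2 (2.2 equiv), THF, −78 °C; then 9, −78 °C to rt; then DMF, 90 °C
Reagents that add atoms: none
Why: Claisen-type C-acylation of the lithium enolate of the aryl ketone (the second equivalent of base deprotonates the more acidic diketone 10 and drives the acylation), followed on heating by intramolecular SNAr of the enolate oxygen on a fluorine-bearing carbon ortho to the aroyl carbonyl, which closes the six-membered pyranone (the known 2-fluorobenzoyl route to chromones; every other closure would give a four-membered ring).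

Step 5
Reactants: 11 4'-O-benzyl-5-deoxy-5-fluorocyclointegrin
Product: 12 4',5-di-O-benzylcyclointegrin
Conditions: BnOH, NaH, DMF, 0 °C to rt
Reagents that add atoms: benzyl alcohol, OCc1ccccc1
Why: SNAr of the C5 fluoride, the only halogen left and activated by the peri C4 carbonyl, by benzyl alkoxide; benzyl is chosen so that a single hydrogenolysis frees both phenols.

Step 6
Reactants: 12 4',5-di-O-benzylcyclointegrin
Product: 13 cyclointegrin
Conditions: H2 (1 atm), Pd/C, EtOAc/MeOH, rt
Reagents that add atoms: none
Why: Hydrogenolysis of the two benzyl aryl ethers over Pd/C; the tetrasubstituted C2=C3 bond of the flavone, the methyl ether and the tertiary alkyl aryl ether should not be touched under one atmosphere of hydrogen at room temperature.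

**Compound list**

1 | 2,2-dimethylcyclopentanone | CC1(C)CCCC1=O | starting material
2 | 6,6-dimethyloxan-2-one (6,6-dimethyltetrahydro-2H-pyran-2-one) | CC1(C)CCCC(=O)O1 | intermediate
3 | 4-(benzyloxy)-1-bromo-2-fluorobenzene | Fc1cc(OCc2ccccc2)ccc1Br | starting material
4 | [4-(benzyloxy)-2-fluorophenyl]lithium | [Li]c1ccc(OCc2ccccc2)cc1F | intermediate
5 | lithium 2-[4-(benzyloxy)-2-fluorophenyl]-6,6-dimethyloxan-2-olate (racemic tetrahedral adduct) | CC1(C)CCCC([O-])(c2ccc(OCc3ccccc3)cc2F)O1.[Li+] | intermediate
6 | lithium 6-[4-(benzyloxy)-2-fluorophenyl]-2-methyl-6-oxohexan-2-olate | CC(C)([O-])CCCC(=O)c1ccc(OCc2ccccc2)cc1F.[Li+] | intermediate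
7 | 9-(benzyloxy)-2,2-dimethyl-3,4,5,6-tetrahydro-2H-1-benzoxocin-6-one | CC1(C)CCCC(=O)c2ccc(OCc3ccccc3)cc2O1 | intermediate
8 | 2,6-difluoro-4-methoxybenzoic acid | COc1cc(F)c(C(=O)O)c(F)c1 | starting material
9 | 2,6-difluoro-4-methoxybenzoyl chloride | COc1cc(F)c(C(=O)Cl)c(F)c1 | intermediate
10 | 9-(benzyloxy)-5-(2,6-difluoro-4-methoxybenzoyl)-2,2-dimethyl-3,4,5,6-tetrahydro-2H-1-benzoxocin-6-one (racemic; present in the flask as its lithium enolate) | CC1(C)CCC(C(=O)c2c(F)cc(OC)cc2F)C(=O)c3ccc(OCc4ccccc4)cc3O1 | intermediate
11 | 4'-O-benzyl-5-deoxy-5-fluorocyclointegrin (the target skeleton with F at C5 and benzyloxy at C4') | COc1cc(F)c2c(=O)c3c(oc2c1)-c1ccc(OCc4ccccc4)cc1OC(C)(C)CC3 | intermediate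
12 | 4',5-di-O-benzylcyclointegrin (the target with benzyloxy at C5 and C4') | COc1cc(OCc5ccccc5)c2c(=O)c3c(oc2c1)-c1ccc(OCc4ccccc4)cc1OC(C)(C)CC3 | intermediate
13 | cyclointegrin | COc1cc(O)c2c(=O)c3c(oc2c1)-c1ccc(O)cc1OC(C)(C)CC3 | target

**Totals.** Total step count: 6. Longest linear sequence: 5 steps (1, 2, 4, 5, 6); step 3 prepares the ring A acid chloride in parallel.

**Steps most likely to fail**

Step 2. The hindered lithium tert-alkoxide may close the eight-membered ring too slowly, so that intermolecular substitution (oligomer formation) or persistence of the six-membered lactol form wins. A second danger is loss of LiF from the aryllithium to an aryne if the addition to 2 is not complete before warming. The fallback sets out from 3 and comes back at 7; it makes the C–O bond first and intermolecularly and closes the eight-membered ring at a C=C bond by metathesis. Compound 3 is lithiated (t-BuLi, THF, −78 °C) and formylated with DMF to 4-(benzyloxy)-2-fluorobenzaldehyde F1. The potassium alkoxide of 2-methylpent-4-en-2-ol (KN(SiMe3)2, THF/DMF) displaces the aldehyde-activated fluoride to give 4-(benzyloxy)-2-[(2-methylpent-4-en-2-yl)oxy]benzaldehyde F2. Addition of CH2=CHMgBr gives the racemic allylic alcohol 1-{4-(benzyloxy)-2-[(2-methylpent-4-en-2-yl)oxy]phenyl}prop-2-en-1-ol F3. Ring-closing metathesis (second-generation Grubbs catalyst, CH2Cl2, 40 °C, high dilution) should give the cis-cycloalkene (4Z)-9-(benzyloxy)-2,2-dimethyl-3,6-dihydro-2H-1-benzoxocin-6-ol F4. Redox isomerisation of the allylic alcohol (RuCl2(PPh3)3, toluene, 110 °C) then gives ketone 7.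

Step 4. The enolate may be acylated on oxygen in place of carbon, or the silylamide base may consume the acid chloride. The fallback sets out from 7 and comes back at 11; it makes the C3–C4 bond by an aldol addition, which has no O- versus C-selectivity problem. The lithium enolate of 7 (LiN(SiMe3)2, THF, −78 °C) is added to 2,6-difluoro-4-methoxybenzaldehyde to give the β-hydroxy ketone 9-(benzyloxy)-5-[(2,6-difluoro-4-methoxyphenyl)(hydroxy)methyl]-2,2-dimethyl-3,4,5,6-tetrahydro-2H-1-benzoxocin-6-one F5 as a diastereomer mixture. Oxidation with Dess–Martin periodinane gives diketone 10, now isolated, and K2CO3 in DMF at 80 °C closes the pyranone to 11.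

Step 5. The alkoxide may add to C2 of the pyranone and open the ring in competition with substitution at C5. The fallback sets out from 8 and comes back at 12; it installs the C5 oxygen before the pyranone exists. Acid 8 with benzyl alcohol and NaH (DMF, 80 °C) should undergo a single SNAr ortho to the carboxylate to give 2-(benzyloxy)-6-fluoro-4-methoxybenzoic acid F6. (COCl)2 with catalytic DMF gives 2-(benzyloxy)-6-fluoro-4-methoxybenzoyl chloride F7. Acylation of the lithium enolate of 7 under the conditions of step 4 gives 9-(benzyloxy)-5-[2-(benzyloxy)-6-fluoro-4-methoxybenzoyl]-2,2-dimethyl-3,4,5,6-tetrahydro-2H-1-benzoxocin-6-one F8, not isolated, whose enolate oxygen displaces the remaining fluoride on heating in DMF to give 12. The route resumes at step 6.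

Further compounds
F1 | step 2 | 4-(benzyloxy)-2-fluorobenzaldehyde | O=Cc1ccc(OCc2ccccc2)cc1F
F2 | step 2 | 4-(benzyloxy)-2-[(2-methylpent-4-en-2-yl)oxy]benzaldehyde | C=CCC(C)(C)Oc1cc(OCc2ccccc2)ccc1C=O
F3 | step 2 | 1-{4-(benzyloxy)-2-[(2-methylpent-4-en-2-yl)oxy]phenyl}prop-2-en-1-ol (racemic) | C=CCC(C)(C)Oc1cc(OCc2ccccc2)ccc1C(O)C=C
F4 | step 2 | (4Z)-9-(benzyloxy)-2,2-dimethyl-3,6-dihydro-2H-1-benzoxocin-6-ol (racemic) | CC1(C)C/C=C\C(O)c2ccc(OCc3ccccc3)cc2O1
F5 | step 4 | 9-(benzyloxy)-5-[(2,6-difluoro-4-methoxyphenyl)(hydroxy)methyl]-2,2-dimethyl-3,4,5,6-tetrahydro-2H-1-benzoxocin-6-one (racemic diastereomer mixture) | CC1(C)CCC(C(O)c2c(F)cc(OC)cc2F)C(=O)c3ccc(OCc4ccccc4)cc3O1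
F6 | step 5 | 2-(benzyloxy)-6-fluoro-4-methoxybenzoic acid | COc1cc(F)c(C(=O)O)c(OCc2ccccc2)c1
F7 | step 5 | 2-(benzyloxy)-6-fluoro-4-methoxybenzoyl chloride | COc1cc(F)c(C(=O)Cl)c(OCc2ccccc2)c1
F8 | step 5 | 9-(benzyloxy)-5-[2-(benzyloxy)-6-fluoro-4-methoxybenzoyl]-2,2-dimethyl-3,4,5,6-tetrahydro-2H-1-benzoxocin-6-one (racemic) | CC1(C)CCC(C(=O)c2c(F)cc(OC)cc2OCc4ccccc4)C(=O)c5ccc(OCc3ccccc3)cc5O1
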